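## Retrosynthetic overview

1. Target ⇐ desilylation, Horner–Wadsworth–Emmons methylenation and C8 angeloylation of a ten-membered α-phosphono trans-6,12-lactone.
2. Ten-membered ring ⇐ C–O-forming ring expansion: ozonolysis (C=C → 2 C=O) of a ring-fusion alkene in an octalin, then C6 carbonyl reduction and acyl transfer O8 → O6; no C–C macrocyclisation.
3. Octalin ⇐ Robinson annulation of 3-methylbut-3-en-2-one onto a cis-fused bicyclic keto-lactone; deconjugative reduction fixes C3 and C4.
4. Keto-lactone ⇐ new tertiary-ketol-directed Evans–Tishchenko redox esterification with lactonisation (makes C10–OAc and the C8–O centre in one step).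
5. ⇐ Mn–H α-hydroxylation and asymmetric Michael addition of triethyl phosphonoacetate to the quinone monoketal of 4-methoxy-2-methylphenol. Ring order: carbocycle B → 8,12-lactone → ring A → cyclodecane by cleavage → 6,12-lactone.

Numbering used below: germacranolide numbering of the target (C1 ketone, C3 carbinol, C4 with methyl C15, C6 lactone carbinol, C7, C8 angelate, C10 with methyl C14 and acetate, C11=C13, C12 lactone carbonyl); α/β = below/above the ring as usually drawn.

Assumption: C11 of all phosphonate intermediates is an epimer mixture of no consequence (destroyed in step 11) and is left undefined in the SMILES, as are the transient centres of ketol 12 and ozonide 18.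

## Route

Step 1
Reactants: 1 4-methoxy-2-methylphenol
Product: 2 4,4-dimethoxy-2-methylcyclohexa-2,5-dien-1-one
Conditions: PhI(OAc)2, MeOH, 0 °C
Reagents that add atoms: methanol (CO)
Why: Iodine(III) oxidative dearomatisation of a p-methoxyphenol with methanol capture at the para carbon gives the quinone monoketal; no stereocentre is formed.

Step 2
Reactants: 2 4,4-dimethoxy-2-methylcyclohexa-2,5-dien-1-one; 3 triethyl phosphonoacetate
Product: 4 ethyl 2-(diethoxyphosphoryl)-2-[(1S)-2,2-dimethoxy-4-methyl-5-oxocyclohex-3-en-1-yl]acetate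
Conditions: (R)-ALB [AlLi-bis((R)-binaphthoxide)] 10 mol %, NaOt-Bu 9 mol %, 4 Å MS, THF, rt
Reagents that add atoms: none
Why: Shibasaki ALB-catalysed asymmetric Michael addition of a Horner–Wadsworth–Emmons reagent to the unsubstituted enone (the 2-methyl enone is less electrophilic), the heterobimetallic binaphthoxide shielding one enone face so that C7 is set as drawn (same facial sense as the (R)-adducts of cyclohexenone).

Step 3
Reactants: 4 Michael adduct
Product: 7 ethyl 2-(diethoxyphosphoryl)-2-[(1S,4R)-4-hydroxy-4-methyl-2,5-dioxocyclohexyl]acetate, via hydroperoxide 5 (not isolated), via hydroxy ketal 6 (not isolated)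
Conditions: Mn(dpm)3 (5 mol %), PhSiH3, O2 (1 atm), i-PrOH/CH2Cl2, 0 °C; P(OEt)3; then 1 M HCl, THF, 0 °C
Reagents that add atoms: dioxygen (O=O); water (O)
Why: Mukaiyama-type Mn–H hydrogen-atom transfer to C9 gives the tertiary α-keto radical at C10, which is trapped by O2 on the face opposite the axial ketal methoxy group (trans to the C7 side chain); phosphite reduces the hydroperoxide (Magnus enone α-hydroxylation) and aqueous acid hydrolyses the ketal to the C8 ketone.

Step 4
Reactants: 7 hydroxy-dione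
Product: 9 (3aS,6R,7aR)-3-(diethoxyphosphoryl)-6-methyl-2,5-dioxooctahydro-1-benzofuran-6-yl acetate, via acetoxy alcohol 8 (not isolated)
Conditions: SmI2 (0.3 equiv, pre-mixed with MeCHO), MeCHO (8 equiv), THF, −10 °C → rt
Reagents that add atoms: acetaldehyde (CC=O)
Why: Proposed new method: the tertiary C10 samarium alkoxide adds to acetaldehyde and the Sm(III)-bound hemiacetal delivers hydride 1,3-diaxially to the chelated C8 ketone through a chair six-membered transition state, so H enters cis to O10 (C8–O ends trans to O10 and cis to C11), the C10 oxygen emerges as the acetate and the new C8 alkoxide lactonises onto the ethyl ester; the closest known reaction is the Evans–Tishchenko anti-reduction of secondary acyclic β-hydroxy ketones, not shown for a tertiary α-ketol donor or a cyclohexane-1,4-dione.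

Step 5
Reactants: 9 bicyclic keto-lactone; 10 3-methylbut-3-en-2-one
Product: 13 tricyclic enone (C1–C6 bond; Δ1(2)-3-one; 4α-methyl; 6β-H; 10α-OAc; cis-fused 8β,12-phosphonolactone), via diketone 11 (not isolated), via ketol 12 (not isolated)
Conditions: cat. H2SO4, toluene, 0 → 60 °C
Reagents that add atoms: none
Why: Acid-catalysed Robinson annulation (enol Michael addition, then aldol condensation): C10 is quaternary so only C6 enolises, the vinyl ketone is attacked anti to the cis-fused lactone (C5 trans to C11), and the C4 methyl equilibrates to the equatorial position cis-1,3 to the C6–C7 bond, which is the required 4α-methyl.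

Step 6
Reactants: 13 tricyclic enone
Product: 16 homoallylic alcohol (3β-OH, 4α-methyl, C1=C6), via silyl dienol ether 14 (not isolated), via deconjugated enone 15 (not isolated)
Conditions: TMSCl, Et3N, DMF, 80 °C; then NaBH4, CeCl3·7H2O, MeOH, −40 → 0 °C
Reagents that add atoms: none
Why: House thermodynamic silylation gives the linear dienol ether (C10 has no H, so the second double bond must be C1=C6), methanolysis protonates C2 kinetically and the transient β,γ-enone is reduced at once (Dauben-type deconjugative borohydride reduction, Luche conditions) by axial hydride to the equatorial 3β-alcohol trans to the C4 methyl before C4 can epimerise.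

Step 7
Reactants: 16 homoallylic alcohol
Product: 17 3-O-tert-butyldimethylsilyl ether of 16
Conditions: TBSCl, imidazole, DMF, rt
Reagents that add atoms: tert-butyldimethylsilyl chloride (CC(C)(C)[Si](C)(C)Cl)
Why: Standard silylation of the only free hydroxyl, so that C3–OH can neither direct nor quench the later borane reduction nor form a hemiketal with C6.

Step 8
Reactants: 17 silyl ether
Product: 19 cyclodecane-1,6-dione (1,6-dioxo; 3β-OTBS; 4α-methyl; 10α-OAc; 8β,12-phosphonolactone), via ozonide 18 (not isolated)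
Conditions: O3, CH2Cl2, −78 °C; PPh3
Reagents that add atoms: ozone ([O-][O+]=O)
Why: Ozonolysis (Criegee mechanism) of the only alkene, the electron-rich tetrasubstituted ring-fusion C1=C6 bond, converts the octalin into the ten-membered 1,6-dione by forming two C=O bonds; no stereocentre is touched.

Step 9
Reactants: 19 cyclodecane-1,6-dione
Product: 21 8β-hydroxy-6α,12-lactone (trans-fused 11-phosphono lactone; 1-oxo; 3β-OTBS; 10α-OAc), via C6 alcohol 20 (not isolated)
Conditions: (S)-Me-CBS (0.5 equiv), BH3·SMe2, THF, −30 °C; MeOH; then CSA (cat.), CH2Cl2, rt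
Reagents that add atoms: none
Why: Corey–Bakshi–Shibata reduction of the less hindered C6 ketone (C1 is flanked by quaternary C10) under (S)-catalyst control (C7 branch large, C5 methylene small) gives the 6R alcohol, and acid-catalysed translactonisation moves the acyl group from O8 to O6 because a trans-fused lactone leaves the cyclodecane an anti-clinal C5–C6–C7–C8 torsion whereas the cis-fused one forces a near-eclipsed torsion.

Step 10
Reactants: 21 8β-hydroxy-6α,12-lactone; 22 angelic acid
Product: 24 8β-angelate of 21, via mixed anhydride 23 (not isolated)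
Conditions: 2,4,6-trichlorobenzoyl chloride, Et3N, toluene, rt; then 21, 80 °C (no DMAP)
Reagents that add atoms: none
Why: Yamaguchi esterification through the mixed anhydride acylates the only free hydroxyl (C8) and, without DMAP, avoids angelate-to-tiglate isomerisation.

Step 11
Reactants: 24 angelate
Product: 25 3-O-TBS ether of the target
Conditions: 37 % aq. CH2O, K2CO3, THF, 0 °C
Reagents that add atoms: formaldehyde (C=O)
Why: Horner–Wadsworth–Emmons olefination of the α-phosphono lactone (by far the most acidic C–H) with formaldehyde unveils the α-methylene lactone and removes the undefined C11 centre.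

Step 12
Reactants: 25 silyl ether
Product: 26 CNP0141210.1 (3S,4S,6R,7S,8R,10R)
Conditions: HF·pyridine, THF, 0 °C → rt
Reagents that add atoms: none
Why: Fluoride desilylation of the secondary TBS ether under mildly acidic conditions leaves the tertiary acetate, angelate, β-hydroxy ketone and α-methylene lactone intact.

## Compound list

1 | 4-methoxy-2-methylphenol | Cc1cc(OC)ccc1O | starting material
2 | 4,4-dimethoxy-2-methylcyclohexa-2,5-dien-1-one | CC1=CC(OC)(OC)C=CC1=O | intermediate
3 | triethyl phosphonoacetate | CCOC(=O)CP(=O)(OCC)OCC | starting material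
4 | ethyl 2-(diethoxyphosphoryl)-2-[(1S)-2,2-dimethoxy-4-methyl-5-oxocyclohex-3-en-1-yl]acetate | CCOC(=O)C(P(=O)(OCC)OCC)[C@H]1CC(=O)C(C)=CC1(OC)OC | intermediate
5 | ethyl 2-(diethoxyphosphoryl)-2-[(1S,4R)-4-hydroperoxy-2,2-dimethoxy-4-methyl-5-oxocyclohexyl]acetate | CCOC(=O)C(P(=O)(OCC)OCC)[C@H]1CC(=O)[C@](C)(OO)CC1(OC)OC | intermediate (not isolated)
6 | ethyl 2-(diethoxyphosphoryl)-2-[(1S,4R)-4-hydroxy-2,2-dimethoxy-4-methyl-5-oxocyclohexyl]acetate | CCOC(=O)C(P(=O)(OCC)OCC)[C@H]1CC(=O)[C@](C)(O)CC1(OC)OC | intermediate (not isolated)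
7 | ethyl 2-(diethoxyphosphoryl)-2-[(1S,4R)-4-hydroxy-4-methyl-2,5-dioxocyclohexyl]acetate | CCOC(=O)C(P(=O)(OCC)OCC)[C@H]1CC(=O)[C@](C)(O)CC1=O | intermediate
8 | ethyl 2-[(1S,2R,4R)-4-acetoxy-2-hydroxy-4-methyl-5-oxocyclohexyl]-2-(diethoxyphosphoryl)acetate | CCOC(=O)C(P(=O)(OCC)OCC)[C@H]1CC(=O)[C@](C)(OC(C)=O)C[C@H]1O | intermediate (not isolated)
9 | (3aS,6R,7aR)-3-(diethoxyphosphoryl)-6-methyl-2,5-dioxooctahydro-1-benzofuran-6-yl acetate (cis-fused; C8–O–C12 lactone, 10α-OAc) | O=C1O[C@@H]2C[C@@](C)(OC(C)=O)C(=O)C[C@@H]2C1P(=O)(OCC)OCC | intermediate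
10 | 3-methylbut-3-en-2-one | CC(=O)C(C)=C | starting material
11 | 1,5-diketone: 9 carrying a 2-methyl-3-oxobutyl group at C6 (α, trans to C11; C4 epimers) | O=C1O[C@@H]2C[C@@](C)(OC(C)=O)C(=O)[C@@H](CC(C)C(C)=O)[C@@H]2C1P(=O)(OCC)OCC | intermediate (not isolated)
12 | tricyclic ketol: C2 of 11 added to the C1 carbonyl (C1–OH) | O=C1O[C@@H]2C[C@@](C)(OC(C)=O)C3(O)CC(=O)C(C)C[C@H]3[C@@H]2C1P(=O)(OCC)OCC | intermediate (not isolated)
13 | tricyclic enone: C1–C6-bonded decalin, Δ1(2)-3-one, 4α-methyl, 6β-H, 10α-acetoxy-10β-methyl, cis-fused 8β,12-lactone with 11-P(O)(OEt)2 | O=C1O[C@@H]2C[C@@](C)(OC(C)=O)C3=CC(=O)[C@@H](C)C[C@H]3[C@@H]2C1P(=O)(OCC)OCC | intermediate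
14 | linear trimethylsilyl dienol ether of 13 (C3–OTMS, C2=C3, C1=C6) | O=C1O[C@@H]2C[C@@](C)(OC(C)=O)C3=C(C[C@H](C)C(O[Si](C)(C)C)=C3)[C@@H]2C1P(=O)(OCC)OCC | intermediate (not isolated)
15 | β,γ-enone: C1=C6 3-ketone isomer of 13 | O=C1O[C@@H]2C[C@@](C)(OC(C)=O)C3=C(C[C@H](C)C(=O)C3)[C@@H]2C1P(=O)(OCC)OCC | intermediate (not isolated)
16 | homoallylic alcohol: 3β-hydroxy-4α-methyl-Δ1(6)-octalin with 10α-OAc and 8β,12-phosphonolactone | O=C1O[C@@H]2C[C@@](C)(OC(C)=O)C3=C(C[C@H](C)[C@@H](O)C3)[C@@H]2C1P(=O)(OCC)OCC | intermediate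
17 | 3-O-TBS ether of 16 | O=C1O[C@@H]2C[C@@](C)(OC(C)=O)C3=C(C[C@H](C)[C@@H](O[Si](C)(C)C(C)(C)C)C3)[C@@H]2C1P(=O)(OCC)OCC | intermediate
18 | ozonide (1,2,4-trioxolane across C1 and C6) of 17 | O=C1O[C@@H]2C[C@@](C)(OC(C)=O)C3(OO4)C[C@H](O[Si](C)(C)C(C)(C)C)[C@@H](C)CC4(O3)[C@@H]2C1P(=O)(OCC)OCC | intermediate (not isolated)
19 | cyclodecane-1,6-dione: 1,6-dioxo, 3β-OTBS, 4α-methyl, 10α-OAc, cis-fused 8β,12-phosphonolactone | O=C1O[C@@H]2C[C@@](C)(OC(C)=O)C(=O)C[C@H](O[Si](C)(C)C(C)(C)C)[C@@H](C)CC(=O)[C@@H]2C1P(=O)(OCC)OCC | intermediate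
20 | 6α-hydroxy-8β,12-lactone (6R alcohol of 19) | O=C1O[C@@H]2C[C@@](C)(OC(C)=O)C(=O)C[C@H](O[Si](C)(C)C(C)(C)C)[C@@H](C)C[C@@H](O)[C@@H]2C1P(=O)(OCC)OCC | intermediate (not isolated)
21 | 8β-hydroxy-6α,12-lactone: trans-fused 11-(diethoxyphosphoryl) lactone, 1-oxo, 3β-OTBS, 10α-OAc | O=C1O[C@@H]2C[C@H](C)[C@@H](O[Si](C)(C)C(C)(C)C)CC(=O)[C@](C)(OC(C)=O)C[C@@H](O)[C@H]2C1P(=O)(OCC)OCC | intermediate
22 | angelic acid, (Z)-2-methylbut-2-enoic acid | C/C=C(/C)C(=O)O | starting material
23 | angelic 2,4,6-trichlorobenzoic anhydride | C/C=C(/C)C(=O)OC(=O)c1c(Cl)cc(Cl)cc1Cl | intermediate (not isolated)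
24 | 8β-angelate of 21 | O=C1O[C@@H]2C[C@H](C)[C@@H](O[Si](C)(C)C(C)(C)C)CC(=O)[C@](C)(OC(C)=O)C[C@@H](OC(=O)/C(C)=C\C)[C@H]2C1P(=O)(OCC)OCC | intermediate
25 | 3-O-TBS ether of the target (α-methylene lactone) | C=C1C(=O)O[C@@H]2C[C@H](C)[C@@H](O[Si](C)(C)C(C)(C)C)CC(=O)[C@](C)(OC(C)=O)C[C@@H](OC(=O)/C(C)=C\C)[C@@H]12 | intermediate
26 | CNP0141210.1: (3S,4S,6R,7S,8R,10R)-10-acetoxy-8-angeloyloxy-3-hydroxy-1-oxogermacr-11(13)-en-6,12-olide | C=C1C(=O)O[C@@H]2C[C@H](C)[C@@H](O)CC(=O)[C@](C)(OC(C)=O)C[C@@H](OC(=O)/C(C)=C\C)[C@@H]12 | target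

## Summary

Total steps: 12 (telescoped one-pot operations counted once). Longest linear sequence: 12 (from 1).

Steps most likely to fail:

Step 4 (the new reaction). A tertiary α-ketol may form the samarium hemiacetal poorly, retro-aldol opening of the tertiary aldolate may compete, and hydride delivery needs the chair with the C7 side chain axial. The fallback uses known chemistry, sets out from 7 and comes back at 9. Evans–Saksena reduction (Me4NBH(OAc)3, AcOH/MeCN, −25 °C) delivers hydride from the C10-bound borate to C8 and gives the anti-diol ester F1. This closes on mildly acidic work-up (cat. TsOH) to the hydroxy keto-lactone F2. The tertiary α-ketol hydroxyl is then acetylated (Ac2O, DMAP, Et3N, 40 °C) to give 9.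

Step 5. Acid-mediated annulation onto a ketone flanked by a quaternary acetoxy carbon may be sluggish, and reversible enolisation could erode the C6 configuration that relays stereochemistry to C4. The fallback sets out from 9 and comes back at 13. TMSOTf/Et3N gives the silyl enol ether F3 (only C6 can enolise). A TiCl4-mediated Mukaiyama–Michael addition to 10 at −78 °C then gives diketone 11, now isolated, under kinetic control anti to the lactone. Pyrrolidine/AcOH in toluene effects the enamine aldol condensation through 12 and equilibrates C4, giving 13.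

Step 9. Facial selectivity at C6 in a flexible ten-membered ring is the least predictable stereochemical event, and over-reduction at C1 is possible; the translactonisation is expected to be downhill for the torsional reason given in the step. The fallback sets out from 19 and comes back at 20. The C6 ketone is reduced with the enantiomeric (R)-Me-CBS catalyst (or whichever hydride gives the other epimer cleanly) to the 6β-alcohol F4. Mitsunobu inversion (PPh3, DIAD, 4-nitrobenzoic acid, toluene) gives the 6α-p-nitrobenzoate F5. Selective methanolysis (K2CO3, MeOH, 0 °C) gives 20, which is translactonised with CSA as in step 9.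

Further compounds
F1 | step 4 | ethyl 2-(diethoxyphosphoryl)-2-[(1S,2R,4R)-2,4-dihydroxy-4-methyl-5-oxocyclohexyl]acetate | CCOC(=O)C(P(=O)(OCC)OCC)[C@H]1CC(=O)[C@](C)(O)C[C@H]1O
F2 | step 4 | (3aS,6R,7aR)-3-(diethoxyphosphoryl)-6-hydroxy-6-methylhexahydro-1-benzofuran-2,5-dione | O=C1O[C@@H]2C[C@@](C)(O)C(=O)C[C@@H]2C1P(=O)(OCC)OCC
F3 | step 5 | trimethylsilyl enol ether of 9 (C1–OTMS, C1=C6) | O=C1O[C@@H]2C[C@@](C)(OC(C)=O)C(O[Si](C)(C)C)=C[C@@H]2C1P(=O)(OCC)OCC
F4 | step 9 | 6β-hydroxy-8β,12-lactone (C6 epimer of 20) | O=C1O[C@@H]2C[C@@](C)(OC(C)=O)C(=O)C[C@H](O[Si](C)(C)C(C)(C)C)[C@@H](C)C[C@H](O)[C@@H]2C1P(=O)(OCC)OCC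
F5 | step 9 | 6α-(4-nitrobenzoate) of 20 | O=C1O[C@@H]2C[C@@](C)(OC(C)=O)C(=O)C[C@H](O[Si](C)(C)C(C)(C)C)[C@@H](C)C[C@@H](OC(=O)c3ccc(cc3)[N+](=O)[O-])[C@@H]2C1P(=O)(OCC)OCC
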